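**Strategy.** Ring B (C5–C6–C7–C8–C9–C10) carries its C7=C8 alkene directly opposite the C5–C10 ring-fusion bond, the retron of a [3+3] annulation between an allylidene phosphorane and an enone. The route builds an acyclic precursor in which an allylic phosphonium salt (future C5–C6–C7) is tied through the C1–C4 chain (2,3-diol as acetonide, C4 gem-dimethyl) to a tetrasubstituted enone (C10=C9–C8=O) already bearing the side chain. One base treatment triggers vinylogous Michael addition (C5–C10, closing ring A) and intramolecular Wittig olefination (C7=C8, closing ring B), giving a labda-5,7-diene. Hydroxyl-directed hydrogenation of the 5,6-alkene, then monoacetylation, finish the target.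

Key step: step 14

Remark: the target is read as methyl (13S)-2α-acetoxy-3α-hydroxylabd-7-en-15-oate (2R,3S,5R,9S,10R,13S); (S)-pantolactone and methyl hydrogen (R)-3-methylglutarate are taken as commercial.

**Step 1**
Reactants: 1 (R)-5-methoxy-3-methyl-5-oxopentanoic acid
Product: 2 (S)-4-methyltetrahydro-2H-pyran-2-one
Conditions: LiBH4, THF, 0 °C to rt; then 2 M HCl, rt
Reagents that add atoms: none
Why: LiBH4 should reduce the methyl ester but not the lithium carboxylate, and acidification should close the δ-lactone without touching the stereocentre (chemoselective half-ester reduction, lactonisation).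

**Step 2**
Reactants: 2 (S)-4-methyltetrahydro-2H-pyran-2-one
Product: 3 methyl (R)-5-iodo-3-methylpentanoate
Conditions: Me3SiI, CH2Cl2, rt; then MeOH, 40 °C
Reagents that add atoms: iodotrimethylsilane C[Si](C)(C)I; methanol CO
Why: Iodide should open the silyl-activated lactone by SN2 attack at the O–CH2 carbon, and methanol should then esterify under the HI formed (silyl iodide lactone cleavage, Fischer esterification); the remote stereocentre is unchanged.

**Step 3**
Reactants: 4 3-methylbut-2-enoic acid; 3 methyl (R)-5-iodo-3-methylpentanoate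
Product: 5 2-[(3S)-5-methoxy-3-methyl-5-oxopentyl]-3-methylbut-3-enoic acid (both C2 epimers)
Conditions: LiN(iPr)2 (2.2 equiv), THF, −78 to 0 °C; then 3, −78 °C to rt; HCl work-up
Reagents that add atoms: none
Why: The dienolate dianion of the unsaturated acid should be alkylated at its α-carbon by the primary iodide, moving the alkene out of conjugation (deconjugative α-alkylation); the new α-centre needs no control because it becomes sp2 in step 5.

**Step 4**
Reactants: 5 2-[(3S)-5-methoxy-3-methyl-5-oxopentyl]-3-methylbut-3-enoic acid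
Product: 7 methyl (3S)-6-acetyl-3,7-dimethyloct-7-enoate, via acid chloride 6 (not isolated)
Conditions: (COCl)2, DMF (cat.), CH2Cl2, 0 °C to rt; then Me2CuLi, Et2O, −78 °C
Reagents that add atoms: lithium dimethylcuprate C[Cu-]C.[Li+]; oxalyl chloride O=C(Cl)C(Cl)=O (gives the chlorine of 6)
Why: The acid chloride should couple with the Gilman reagent to the methyl ketone without attack on the methyl ester (acyl chloride–organocuprate ketone synthesis).

**Step 5**
Reactants: 7 methyl (3S)-6-acetyl-3,7-dimethyloct-7-enoate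
Product: 8 methyl (3S)-3,7-dimethyl-6-[1-(trimethylsilyloxy)ethylidene]oct-7-enoate (E/Z mixture)
Conditions: Me3SiOTf, Et3N, CH2Cl2, 0 °C
Reagents that add atoms: trimethylsilyl trifluoromethanesulfonate C[Si](C)(C)OS(=O)(=O)C(F)(F)F
Why: Soft enolisation should remove the doubly activated α-hydrogen and give the conjugated 2-silyloxy-1,3-diene needed as a vinylogous nucleophile (silyl enol ether formation).

**Step 6**
Reactants: 9 (S)-pantolactone
Product: 10 (S)-3,3-dimethylbutane-1,2,4-triol
Conditions: LiAlH4, THF, 0 °C to reflux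
Reagents that add atoms: none
Why: Hydride reduction of the lactone should give the triol with the carbinol stereocentre (future C3) untouched (ester reduction).

**Step 7**
Reactants: 10 (S)-3,3-dimethylbutane-1,2,4-triol
Product: 11 [(2S,4S)-2-(4-methoxyphenyl)-5,5-dimethyl-1,3-dioxan-4-yl]methanol
Conditions: 4-MeOC6H4CH(OMe)2, CSA (cat.), CH2Cl2, rt
Reagents that add atoms: 4-methoxybenzaldehyde dimethyl acetal COC(OC)c1ccc(OC)cc1
Why: Under thermodynamic control the aryl acetal should form the six-membered 1,3-dioxane on the secondary and the neopentyl hydroxyl with the aryl group equatorial, leaving the primary alcohol (future C2) free (acetalisation).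

**Step 8**
Reactants: 11 [(2S,4S)-2-(4-methoxyphenyl)-5,5-dimethyl-1,3-dioxan-4-yl]methanol
Product: 12 (2S,4S)-2-(4-methoxyphenyl)-5,5-dimethyl-1,3-dioxane-4-carbaldehyde
Conditions: Dess–Martin periodinane, NaHCO3, CH2Cl2, rt
Reagents that add atoms: none
Why: The buffered periodinane oxidation should give the α-alkoxy aldehyde without epimerisation (Dess–Martin oxidation).

**Step 9**
Reactants: 12 (2S,4S)-2-(4-methoxyphenyl)-5,5-dimethyl-1,3-dioxane-4-carbaldehyde; 8 methyl (3S)-3,7-dimethyl-6-[1-(trimethylsilyloxy)ethylidene]oct-7-enoate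
Product: 13 methyl (3S,9R)-6-acetyl-9-hydroxy-9-[(2S,4S)-2-(4-methoxyphenyl)-5,5-dimethyl-1,3-dioxan-4-yl]-3,7-dimethylnon-6-enoate (E/Z mixture at the enone)
Conditions: BF3·OEt2, CH2Cl2, −78 °C
Reagents that add atoms: none
Why: In this vinylogous Mukaiyama aldol the dienol ether should react at its unhindered terminal CH2 (its α-carbon is fully substituted), and the non-chelated α-alkoxy aldehyde should be attacked in the Felkin–Anh sense, giving the 2,3-anti (erythro) carbinol, i.e. (R) at future C2.

**Step 10**
Reactants: 13 aldol adduct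
Product: 14 methyl (3S)-6-acetyl-8-[(4R,5S)-5-(1-hydroxy-2-methylpropan-2-yl)-2,2-dimethyl-1,3-dioxolan-4-yl]-3,7-dimethyloct-6-enoate
Conditions: Me2C(OMe)2, acetone, CSA (cat.), rt
Reagents that add atoms: 2,2-dimethoxypropane COC(C)(C)OC
Why: Acid-catalysed trans-acetalisation should move the protection to the cis-dioxolane on O-2/O-3, the ring size favoured by acetone ketals, and free the neopentyl C5 alcohol.

**Step 11**
Reactants: 14 acetonide alcohol
Product: 15 methyl (3S)-6-acetyl-8-[(4R,5S)-2,2-dimethyl-5-(2-methyl-1-oxopropan-2-yl)-1,3-dioxolan-4-yl]-3,7-dimethyloct-6-enoate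
Conditions: Dess–Martin periodinane, NaHCO3, CH2Cl2, rt
Reagents that add atoms: none
Why: Oxidation of the neopentyl alcohol should give an aldehyde that has no α-hydrogen and so cannot epimerise or enolise (Dess–Martin oxidation).

**Step 12**
Reactants: 15 neopentyl aldehyde
Product: 16 methyl (3S)-6-acetyl-8-[(4R,5S)-5-(3-hydroxy-2-methylpent-4-en-2-yl)-2,2-dimethyl-1,3-dioxolan-4-yl]-3,7-dimethyloct-6-enoate (both carbinol epimers)
Conditions: CH2=CHMgBr, THF, −78 °C
Reagents that add atoms: vinylmagnesium bromide C=C[Mg]Br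
Why: At −78 °C the Grignard reagent should add to the aldehyde much faster than to the hindered tetrasubstituted enone or the ester (1,2-addition); the carbinol configuration is lost in step 13.

**Step 13**
Reactants: 16 allylic alcohol
Product: 17 {(2E)-4-[(4S,5R)-5-{(6S)-3-acetyl-8-methoxy-2,6-dimethyl-8-oxooct-2-en-1-yl}-2,2-dimethyl-1,3-dioxolan-4-yl]-4-methylpent-2-en-1-yl}triphenylphosphonium bromide
Conditions: PPh3·HBr, MeCN, rt
Reagents that add atoms: triphenylphosphine hydrobromide [Br-].c1ccc(cc1)[PH+](c1ccccc1)c1ccccc1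
Why: Ionisation of the allylic alcohol and capture of the allyl cation by PPh3 at the unhindered primary terminus should give the E allylic phosphonium salt with allylic transposition (SN1/SN2′ phosphonium salt formation).

**Step 14**
Reactants: 17 allylic phosphonium bromide
Product: 20 methyl (13S)-2α,3α-(isopropylidenedioxy)labda-5,7-dien-15-oate, via allylic ylide 18 (not isolated), via keto ylide 19 (not isolated)
Conditions: KN(SiMe3)2 (1.05 equiv), THF, −78 °C; then toluene, 80 °C, 0.005 M
Reagents that add atoms: none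
Why: KN(SiMe3)2 converts the salt into allylic ylide 18, whose γ-carbon (C5) adds in a vinylogous Michael sense to C10 of the tethered enone (6-exo-trig, closing ring A and forming C5–C10); proton return from the phosphonium arm to the enolate gives keto ylide 19, which closes ring B by intramolecular Wittig olefination of the C8 ketone (6-exo-trig attack of C7 on the carbonyl, forming C7=C8) and leaves C5=C6 as a second, removable alkene. The closest known reaction type is the [3+3] cyclohexadiene annulation of allylidenetriphenylphosphoranes with enones, which is also known for β,β-disubstituted, α-substituted acceptors that create a quaternary carbon. C10 is set in the chair-like Michael transition state of ring A, in which the cis-fused acetonide holds O-3 axial and O-2 equatorial and the C10 methyl goes axial while the bulkier acyl-bearing C9 branch stays equatorial, which gives the 10β-methyl relative to the 2α,3α-oxygens. C9 is set when the enolate carbon is protonated intramolecularly, through a six-membered transition state, from the face turned towards the C5–C7 arm; this hydrogen becomes the axial 9α-hydrogen on ring closure. The step needs γ- rather than α-attack of the ylide and Michael addition before any olefination, and both are secured by ring size, since α-attack or direct Wittig reaction would have to close eight- or ten-membered rings. High dilution and the irreversible Wittig step should pull the hindered, reversible Michael addition forward.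

**Step 15**
Reactants: 20 methyl (13S)-2α,3α-(isopropylidenedioxy)labda-5,7-dien-15-oate
Product: 21 methyl (13S)-2α,3α-dihydroxylabda-5,7-dien-15-oate
Conditions: PPTS, MeOH, 40 °C
Reagents that add atoms: none
Why: Mild acid-catalysed trans-ketalisation to methanol should release the cis-diol without isomerising the diene (acetonide cleavage).

**Step 16**
Reactants: 21 methyl (13S)-2α,3α-dihydroxylabda-5,7-dien-15-oate
Product: 22 methyl (13S)-2α,3α-dihydroxylabd-7-en-15-oate
Conditions: [Ir(cod)(PCy3)(py)]PF6 (5 mol %), H2 (1 atm), CH2Cl2, 0 °C, stopped after 1 equiv H2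
Reagents that add atoms: none
Why: The axial 3α-hydroxyl, homoallylic to C5=C6, should bind the cationic iridium catalyst and deliver H2 to the α-face of the 5,6-alkene, setting H-5α (trans ring fusion), while the remote, undirected 7,8-alkene is left (hydroxyl-directed homogeneous hydrogenation).

**Step 17**
Reactants: 22 methyl (13S)-2α,3α-dihydroxylabd-7-en-15-oate
Product: 23 methyl (13S)-2α-acetoxy-3α-hydroxylabd-7-en-15-oate (target)
Conditions: Ac2O (1.1 equiv), pyridine, DMAP (cat.), CH2Cl2, −20 to 0 °C
Reagents that add atoms: acetic anhydride CC(=O)OC(C)=O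
Why: The equatorial 2α-hydroxyl should be acylated much faster than the axial, neopentyl 3α-hydroxyl next to the gem-dimethyl carbon (selective acylation).

**Compound list**

1 | (R)-5-methoxy-3-methyl-5-oxopentanoic acid (methyl hydrogen (R)-3-methylglutarate) | COC(=O)C[C@H](C)CC(=O)O | starting material
2 | (S)-4-methyltetrahydro-2H-pyran-2-one | C[C@H]1CCOC(=O)C1 | intermediate
3 | methyl (R)-5-iodo-3-methylpentanoate | COC(=O)C[C@@H](C)CCI | intermediate
4 | 3-methylbut-2-enoic acid | CC(C)=CC(=O)O | starting material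
5 | 2-[(3S)-5-methoxy-3-methyl-5-oxopentyl]-3-methylbut-3-enoic acid (both C2 epimers) | COC(=O)C[C@@H](C)CCC(C(=O)O)C(C)=C | intermediate
6 | acid chloride of 5 | COC(=O)C[C@@H](C)CCC(C(=O)Cl)C(C)=C | intermediate (not isolated)
7 | methyl (3S)-6-acetyl-3,7-dimethyloct-7-enoate (both C6 epimers) | COC(=O)C[C@@H](C)CCC(C(C)=O)C(C)=C | intermediate
8 | methyl (3S)-3,7-dimethyl-6-[1-(trimethylsilyloxy)ethylidene]oct-7-enoate (E/Z mixture) | COC(=O)C[C@@H](C)CCC(=C(C)O[Si](C)(C)C)C(C)=C | intermediate
9 | (S)-pantolactone, (S)-3-hydroxy-4,4-dimethyldihydrofuran-2(3H)-one | CC1(C)COC(=O)[C@H]1O | starting material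
10 | (S)-3,3-dimethylbutane-1,2,4-triol | OC[C@@H](O)C(C)(C)CO | intermediate
11 | [(2S,4S)-2-(4-methoxyphenyl)-5,5-dimethyl-1,3-dioxan-4-yl]methanol | OC[C@H]1O[C@@H](c2ccc(OC)cc2)OCC1(C)C | intermediate
12 | (2S,4S)-2-(4-methoxyphenyl)-5,5-dimethyl-1,3-dioxane-4-carbaldehyde | O=C[C@H]1O[C@@H](c2ccc(OC)cc2)OCC1(C)C | intermediate
13 | methyl (3S,9R)-6-acetyl-9-hydroxy-9-[(2S,4S)-2-(4-methoxyphenyl)-5,5-dimethyl-1,3-dioxan-4-yl]-3,7-dimethylnon-6-enoate (E/Z at the enone) | COC(=O)C[C@@H](C)CCC(C(C)=O)=C(C)C[C@@H](O)[C@H]1O[C@@H](c2ccc(OC)cc2)OCC1(C)C | intermediate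
14 | methyl (3S)-6-acetyl-8-[(4R,5S)-5-(1-hydroxy-2-methylpropan-2-yl)-2,2-dimethyl-1,3-dioxolan-4-yl]-3,7-dimethyloct-6-enoate | COC(=O)C[C@@H](C)CCC(C(C)=O)=C(C)C[C@H]1OC(C)(C)O[C@H]1C(C)(C)CO | intermediate
15 | methyl (3S)-6-acetyl-8-[(4R,5S)-2,2-dimethyl-5-(2-methyl-1-oxopropan-2-yl)-1,3-dioxolan-4-yl]-3,7-dimethyloct-6-enoate | COC(=O)C[C@@H](C)CCC(C(C)=O)=C(C)C[C@H]1OC(C)(C)O[C@H]1C(C)(C)C=O | intermediate
16 | methyl (3S)-6-acetyl-8-[(4R,5S)-5-(3-hydroxy-2-methylpent-4-en-2-yl)-2,2-dimethyl-1,3-dioxolan-4-yl]-3,7-dimethyloct-6-enoate (both carbinol epimers) | COC(=O)C[C@@H](C)CCC(C(C)=O)=C(C)C[C@H]1OC(C)(C)O[C@H]1C(C)(C)C(O)C=C | intermediate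
17 | {(2E)-4-[(4S,5R)-5-{(6S)-3-acetyl-8-methoxy-2,6-dimethyl-8-oxooct-2-en-1-yl}-2,2-dimethyl-1,3-dioxolan-4-yl]-4-methylpent-2-en-1-yl}triphenylphosphonium bromide | COC(=O)C[C@@H](C)CCC(C(C)=O)=C(C)C[C@H]1OC(C)(C)O[C@H]1C(C)(C)/C=C/C[P+](c2ccccc2)(c3ccccc3)c4ccccc4.[Br-] | intermediate
18 | allylic ylide from 17 (P=CH–CH=CH–, otherwise as 17) | COC(=O)C[C@@H](C)CCC(C(C)=O)=C(C)C[C@H]1OC(C)(C)O[C@H]1C(C)(C)/C=C/C=P(c2ccccc2)(c3ccccc3)c4ccccc4 | intermediate (not isolated)
19 | keto ylide: ring A closed (C5–C10), C10 quaternary methyl, C9 carrying side chain and acetyl, exocyclic C5=C6–C7=PPh3 | COC(=O)C[C@@H](C)CC[C@@H](C(C)=O)[C@@]1(C)C[C@H]2OC(C)(C)O[C@H]2C(C)(C)C1=CC=P(c3ccccc3)(c4ccccc4)c5ccccc5 | intermediate (not isolated)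
20 | methyl (13S)-2α,3α-(isopropylidenedioxy)labda-5,7-dien-15-oate | COC(=O)C[C@@H](C)CC[C@H]1C(C)=CC=C2C(C)(C)[C@@H]3OC(C)(C)O[C@@H]3C[C@]12C | intermediate
21 | methyl (13S)-2α,3α-dihydroxylabda-5,7-dien-15-oate | COC(=O)C[C@@H](C)CC[C@H]1C(C)=CC=C2C(C)(C)[C@H](O)[C@H](O)C[C@]12C | intermediate
22 | methyl (13S)-2α,3α-dihydroxylabd-7-en-15-oate | COC(=O)C[C@@H](C)CC[C@H]1C(C)=CC[C@H]2C(C)(C)[C@H](O)[C@H](O)C[C@]12C | intermediate
23 | methyl (13S)-2α-acetoxy-3α-hydroxylabd-7-en-15-oate | COC(=O)C[C@@H](C)CC[C@H]1C(C)=CC[C@H]2C(C)(C)[C@H](O)[C@H](OC(C)=O)C[C@]12C | target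

**Step count and risks**

Total steps: 17. Longest linear sequence: 14 steps (steps 1–5 and 9–17, from 1 to 23).

Steps most likely to fail:

1. Step 14. The hindered vinylogous Michael addition (C5 next to a quaternary carbon onto a fully substituted enone carbon) may reverse or lose to intermolecular olefination, and intermolecular proton exchange may erode the facial control at C9. Fallback: setting out from allylic alcohol 16, PBr3 (Et2O, 0 °C) should give, with allylic transposition, the primary (E)-allylic bromide F1. Heating with P(OEt)3 (Arbuzov reaction) should give the diethyl (E)-allylphosphonate F2. LiN(iPr)2 (2 equiv) in THF/HMPA at −78 °C should add the more nucleophilic phosphonate-stabilised allyl anion through its γ-carbon to the enone, and warming with KOt-Bu should close ring B by a Horner–Wadsworth–Emmons reaction; the sequence returns to the route at diene 20.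

2. Step 16. Chemoselectivity between the two ring alkenes may be lost (over-reduction or 1,4-addition), or hydrogen may be delivered to the wrong face of C5. Fallback: setting out from acetonide 20, hydrogenation over Raney Ni in EtOAc, relying on addition to the less hindered α-face of the 5,6-bond as in the conversion of steroidal 5,7-dienes into 5α-7-enes, should give the 7-ene acetonide F3. PPTS/MeOH should then release the diol, returning at 22.

3. Step 9. Facial selectivity at the aldehyde may be poor (Felkin–Anh against chelation), and the aryl acetal may suffer under BF3. Fallback: setting out from aldehyde 12, addition of 8 under chelation control (MgBr2·OEt2, CH2Cl2, −78 °C) should give the C2-epimeric alcohol F4. Mitsunobu inversion (4-nitrobenzoic acid, PPh3, DIAD) should give the inverted 4-nitrobenzoate F5, and K2CO3/MeOH should cleave it, returning at 13.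

**Further compounds**

F1 | step 14 | (E)-allylic bromide: methyl (3S)-6-acetyl-8-[(4R,5S)-5-((E)-5-bromo-2-methylpent-3-en-2-yl)-2,2-dimethyl-1,3-dioxolan-4-yl]-3,7-dimethyloct-6-enoate | COC(=O)C[C@@H](C)CCC(C(C)=O)=C(C)C[C@H]1OC(C)(C)O[C@H]1C(C)(C)/C=C/CBr
F2 | step 14 | diethyl (E)-allylphosphonate: methyl (3S)-6-acetyl-8-[(4R,5S)-5-((E)-5-(diethoxyphosphoryl)-2-methylpent-3-en-2-yl)-2,2-dimethyl-1,3-dioxolan-4-yl]-3,7-dimethyloct-6-enoate | COC(=O)C[C@@H](C)CCC(C(C)=O)=C(C)C[C@H]1OC(C)(C)O[C@H]1C(C)(C)/C=C/CP(=O)(OCC)OCC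
F3 | step 16 | methyl (13S)-2α,3α-(isopropylidenedioxy)labd-7-en-15-oate | COC(=O)C[C@@H](C)CC[C@H]1C(C)=CC[C@H]2C(C)(C)[C@@H]3OC(C)(C)O[C@@H]3C[C@]12C
F4 | step 9 | C2 epimer of 13, methyl (3S,9S)-6-acetyl-9-hydroxy-9-[(2S,4S)-2-(4-methoxyphenyl)-5,5-dimethyl-1,3-dioxan-4-yl]-3,7-dimethylnon-6-enoate | COC(=O)C[C@@H](C)CCC(C(C)=O)=C(C)C[C@H](O)[C@H]1O[C@@H](c2ccc(OC)cc2)OCC1(C)C
F5 | step 9 | 4-nitrobenzoate of 13 (9R) | COC(=O)C[C@@H](C)CCC(C(C)=O)=C(C)C[C@@H](OC(=O)c2ccc(cc2)[N+](=O)[O-])[C@H]1O[C@@H](c3ccc(OC)cc3)OCC1(C)C
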